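Slowness came first. Pre-initiator turned into initiator with a half-life of 0.363 h, longer than the 0.099 h of initiator or the 0.066 h of living end, so chains arrived gradually, and I looked for a number that did not need that timing.

free monomer 3.0 M; transfer agent 0.0900 M; pre-initiator 2.5 mol%; time 8.0 h

    free monomer + initiator → living end + monomer in chains (k1 = 6.51 × 10⁻⁴ /M/s)
    free monomer + living end → monomer in chains + living end, rate k2*[living end]*[free monomer] (k2 = 0.0693 /M/s)
    living end + transfer agent → dead chain (k3 = 0.0324 /M/s)
    pre-initiator → initiator (k4 = 5.31 × 10⁻⁴ /s)
    2 free monomer → self-condensation product (k5 = 4.23 × 10⁻⁷ /M/s)

- a species is counted by the free monomer in it: one self-condensation product counts as two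
- a step written with two of one species runs at k times the square of its concentration and takes two of it each time
- the average divides the monomer in chains by the number of chains begun, living and dead together
- run time (flask): 8.0 h

- average number of monomer units in a chain (chains begun, living or dead) at 8.0 h
- part of the free monomer that has reacted at 8.0 h

Free monomer and transfer agent are both consumed in proportion to c(living end), so time drops out when their logarithmic falls are divided. This gave me a selectivity factor S, the propagation constant over the transfer constant, 2.14: the decades free monomer loses for each decade transfer agent loses, with initiation and self-condensation set aside.

I took two extreme versions. In the first, I simply supposed that every pre-initiator begins a chain and that free monomer is used to the end, which makes dp 40.0. In the second, c(transfer agent) stays at its charge, a pseudo-first-order picture, and stopping the 0.0750 M of chains leaves 16.8% of the free monomer, with dp 33.3.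

I placed the real flask between them, since its transfer agent thins yet outlasts the chains, which makes pre-initiator the limiting reagent. With each chain stopped, transfer agent falls to 16.7% of its charge. Raising that to the power S, I committed to c = 97.8% and dp = 39.1.

The forecast gave dp 40.2 (38.5 to 42) and c 97.5% (96.5% to 98.3%), a c lower than mine, noting that “Initiation slows as monomer is consumed”.

The simulation gave dp 40.0 and c 97.4%, inside the forecast's ranges . In this flask 20% of the transfer agent remained at 8.00 h, and that fraction to the power S gives 3.04% against the 2.6% of free monomer found, while the half-life of free monomer by initiation at that time, 130 h, was longer than the run. The neighbouring flask with 0.36 M of transfer agent kept 79% of it, which S turns into 60.4%, and it held 56.2% of its free monomer.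

Its constants stand for no real mixture; the run is a simulation.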